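**Plan**

- Retrosynthesis: the ring C phenol is unmasked last. The pyranone is then cut at C4–C4a (Friedel–Crafts), at O1–C2 (enol ether, back to 3,4-dimethoxyphenol) and at C2–C3 (Meldrum's acid homologation of dihydroferulic acid).
- Forward: dihydroferulic acid supplies ring C, the two-carbon tether and C2, and Meldrum's acid supplies C3 and C4. Ring A is attached through O1 by vinylic substitution of an enol triflate, and the pyranone ring closes last.
- Enabling feature: C4a of ring A lies ortho to O1 and para to the C7 methoxy group. It is the most electron-rich free carbon of the 3,4-dimethoxyphenyl ether, so the C4 acyl carbon can be delivered there.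
- Stereochemistry: the target has no stereocentre, and the enol ether geometry is erased in the acidic ring closure.

Key step: step 6

Remark: the enol triflate and the aryloxy enoates are drawn as Z isomers (ester cis to the oxygen substituent). Their geometry is assumed to be immaterial because it equilibrates under the acid of the ring closure.

**Step 1**
Reactants: 1 dihydroferulic acid [3-(4-hydroxy-3-methoxyphenyl)propanoic acid]
Product: 2 3-(4-acetoxy-3-methoxyphenyl)propanoic acid
Conditions: Ac2O, pyridine, 0 °C → rt; then H2O, aq. HCl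
Reagents that add atoms: acetic anhydride, CC(=O)OC(C)=O
Why: Pyridine-mediated O-acetylation of the phenol (nucleophilic acyl substitution) is fast, any mixed anhydride at the carboxyl group is hydrolysed back to the acid on aqueous work-up, and the acetate both masks the phenol and makes ring C less electron-rich for the later acylation.

**Step 2**
Reactants: 2 3-(4-acetoxy-3-methoxyphenyl)propanoic acid; 3 Meldrum's acid (2,2-dimethyl-1,3-dioxane-4,6-dione)
Product: 5 tert-butyl 5-(4-acetoxy-3-methoxyphenyl)-3-oxopentanoate, via acyl Meldrum's acid 4 (not isolated)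
Conditions: DCC, DMAP, CH2Cl2, 0 °C → rt; filter, aq. KHSO4 wash; then t-BuOH, toluene, 90 °C
Reagents that add atoms: tert-butanol, CC(C)(C)O
Why: Carbodiimide/DMAP activation (Steglich-type) C-acylates Meldrum's acid, and heating adduct 4 with tert-butanol expels acetone and CO2 through an acylketene that the alcohol traps, which is the standard Meldrum's acid homologation of an acid to a β-keto ester and leaves the aryl acetate untouched.

**Step 3**
Reactants: 5 tert-butyl 5-(4-acetoxy-3-methoxyphenyl)-3-oxopentanoate
Product: 6 tert-butyl (Z)-5-(4-acetoxy-3-methoxyphenyl)-3-{[(trifluoromethyl)sulfonyl]oxy}pent-2-enoate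
Conditions: Tf2O, i-Pr2NEt, CH2Cl2, −78 °C → 0 °C
Reagents that add atoms: trifluoromethanesulfonic anhydride, O=S(=O)(OS(=O)(=O)C(F)(F)F)C(F)(F)F
Why: O-Sulfonylation of the amine-generated enolate of the β-keto ester (enol triflate formation) is standard, should favour the Z isomer in CH2Cl2 through the internally hydrogen-bonded cis-enol, and the hindered amine at low temperature should spare the aryl acetate.

**Step 4**
Reactants: 6 tert-butyl (Z)-5-(4-acetoxy-3-methoxyphenyl)-3-{[(trifluoromethyl)sulfonyl]oxy}pent-2-enoate; 7 3,4-dimethoxyphenol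
Product: 8 tert-butyl (Z)-5-(4-acetoxy-3-methoxyphenyl)-3-(3,4-dimethoxyphenoxy)pent-2-enoate
Conditions: K2CO3, DMF, 0 °C → rt; 7 (1.0 equiv) added slowly
Reagents that add atoms: none
Why: Nucleophilic vinylic substitution by addition–elimination, in which phenoxide adds to the β-carbon of the β-triflyloxy enoate and triflate leaves (an elimination–addition path through the allenoate would converge on the same enol ether), is the classical entry to 3-aryloxyalk-2-enoates, and one equivalent of 7 added slowly in the cold is meant to let substitution outrun acetyl transfer from ring C.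

**Step 5**
Reactants: 8 tert-butyl (Z)-5-(4-acetoxy-3-methoxyphenyl)-3-(3,4-dimethoxyphenoxy)pent-2-enoate
Product: 9 (Z)-5-(4-acetoxy-3-methoxyphenyl)-3-(3,4-dimethoxyphenoxy)pent-2-enoic acid
Conditions: CF3CO2H, CH2Cl2 (1:4), 0 °C → rt, N2 sweep; evaporate from toluene
Reagents that add atoms: none
Why: Acidolysis of the tert-butyl ester (alkyl–oxygen cleavage with loss of isobutene) should free the acid under anhydrous conditions that hydrolyse neither the aryl acetate nor the ester-conjugated enol ether.

**Step 6**
Reactants: 9 (Z)-5-(4-acetoxy-3-methoxyphenyl)-3-(3,4-dimethoxyphenoxy)pent-2-enoic acid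
Product: 10 2-[2-(4-acetoxy-3-methoxyphenyl)ethyl]-6,7-dimethoxy-4H-chromen-4-one
Conditions: Eaton's reagent (7.7 wt% P2O5 in MeSO3H), rt → 40 °C; then ice–water
Reagents that add atoms: none
Why: P2O5–MeSO3H turns the carboxylic acid into a mixed anhydride or acylium ion whose carbon (future C4) attacks the aryloxy ring in an intramolecular Friedel–Crafts acylation, and loss of the ring proton re-aromatises ring A to leave the 4-pyranone. The closest known reaction type is the acid-mediated cyclisation of 3-aryloxyalk-2-enoic acids to 2-substituted chromones. The pyranone closes as a six-membered ring: the acyl carbon, held on the O1–C2=C3–C4 tether, bonds to the ortho carbon of ring A, formally a 6-exo-dig attack on the acylium carbon with the arene as π-nucleophile. No stereocentre is formed, and only the Z isomer can close, but any E isomer should feed into it by reversible protonation at C2 of the acid (C3 of the chromone), so the geometry of 9 need not be uniform. The step needs acylation at the ring A carbon para to a methoxy group instead of the carbon wedged between O1 and a methoxy group, which the para donor and the lower crowding should secure. It also needs ring closure to outrun intermolecular acylation, which the three oxygen donors of ring A and the deactivating acetate on ring C should secure.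

**Step 7**
Reactants: 10 2-[2-(4-acetoxy-3-methoxyphenyl)ethyl]-6,7-dimethoxy-4H-chromen-4-one
Product: 11 2-[2-(4-hydroxy-3-methoxyphenyl)ethyl]-6,7-dimethoxy-4H-chromen-4-one (target)
Conditions: K2CO3 (0.2 equiv), MeOH, 0 °C → rt; then aq. NH4Cl
Reagents that add atoms: none
Why: Base-catalysed transesterification of the aryl acetate with methanol should free the phenol quickly, while the chromone and the three methyl ethers tolerate catalytic carbonate in the cold.

**Compound list**

1 | dihydroferulic acid, 3-(4-hydroxy-3-methoxyphenyl)propanoic acid | COc1cc(CCC(=O)O)ccc1O | starting material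
2 | 3-(4-acetoxy-3-methoxyphenyl)propanoic acid | COc1cc(CCC(=O)O)ccc1OC(C)=O | intermediate
3 | Meldrum's acid, 2,2-dimethyl-1,3-dioxane-4,6-dione | CC1(C)OC(=O)CC(=O)O1 | starting material
4 | 5-[3-(4-acetoxy-3-methoxyphenyl)-1-hydroxypropylidene]-2,2-dimethyl-1,3-dioxane-4,6-dione (acyl Meldrum's acid, enol form) | COc1cc(CCC(O)=C2C(=O)OC(C)(C)OC2=O)ccc1OC(C)=O | intermediate (not isolated)
5 | tert-butyl 5-(4-acetoxy-3-methoxyphenyl)-3-oxopentanoate | COc1cc(CCC(=O)CC(=O)OC(C)(C)C)ccc1OC(C)=O | intermediate
6 | tert-butyl (Z)-5-(4-acetoxy-3-methoxyphenyl)-3-{[(trifluoromethyl)sulfonyl]oxy}pent-2-enoate | CC(C)(C)OC(=O)/C=C(\OS(=O)(=O)C(F)(F)F)CCc1ccc(OC(C)=O)c(OC)c1 | intermediate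
7 | 3,4-dimethoxyphenol | COc1ccc(O)cc1OC | starting material
8 | tert-butyl (Z)-5-(4-acetoxy-3-methoxyphenyl)-3-(3,4-dimethoxyphenoxy)pent-2-enoate | CC(C)(C)OC(=O)/C=C(\Oc1ccc(OC)c(OC)c1)CCc1ccc(OC(C)=O)c(OC)c1 | intermediate
9 | (Z)-5-(4-acetoxy-3-methoxyphenyl)-3-(3,4-dimethoxyphenoxy)pent-2-enoic acid | O=C(O)/C=C(\Oc1ccc(OC)c(OC)c1)CCc1ccc(OC(C)=O)c(OC)c1 | intermediate
10 | 2-[2-(4-acetoxy-3-methoxyphenyl)ethyl]-6,7-dimethoxy-4H-chromen-4-one | COc1cc(CCc2cc(=O)c3cc(OC)c(OC)cc3o2)ccc1OC(C)=O | intermediate
11 | 2-[2-(4-hydroxy-3-methoxyphenyl)ethyl]-6,7-dimethoxy-4H-chromen-4-one | COc1cc(CCc2cc(=O)c3cc(OC)c(OC)cc3o2)ccc1O | target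

Total step count: 7. Longest linear sequence: 7 steps (1 → 11).

**Steps most likely to fail**

Step 4. The vinylic substitution may be slow enough for phenoxide to strip the acetyl group from ring C, and the freed ring C phenoxide would then attack the triflate itself. Base-induced elimination of triflate may also compete. The fallback sets out from 1 and comes back at 8, carrying ring C as an allyl ether that phenoxide cannot attack. The dianion of 1 would be O-allylated (allyl bromide, aq. NaOH, EtOH, reflux, then HCl) to 3-[4-(allyloxy)-3-methoxyphenyl]propanoic acid F1. F1 would be coupled with 3 as in step 2 to the acyl Meldrum's acid 5-{3-[4-(allyloxy)-3-methoxyphenyl]-1-hydroxypropylidene}-2,2-dimethyl-1,3-dioxane-4,6-dione F2 and heated with tert-butanol to tert-butyl 5-[4-(allyloxy)-3-methoxyphenyl]-3-oxopentanoate F3. Triflation as in step 3 would give tert-butyl (Z)-5-[4-(allyloxy)-3-methoxyphenyl]-3-{[(trifluoromethyl)sulfonyl]oxy}pent-2-enoate F4. Substitution with 7 could then be driven with excess K2CO3 in warm DMF to tert-butyl (Z)-5-[4-(allyloxy)-3-methoxyphenyl]-3-(3,4-dimethoxyphenoxy)pent-2-enoate F5. Deallylation with Pd(PPh3)4 (zerovalent palladium) and morpholine in THF should give tert-butyl (Z)-3-(3,4-dimethoxyphenoxy)-5-(4-hydroxy-3-methoxyphenyl)pent-2-enoate F6, and Ac2O in pyridine would acetylate it to 8.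

Step 6. In the protic superacid the enol ether may be protonated and then hydrolysed or decarboxylated before the ring closes, or the acetate may be lost and intermolecular acylation may follow. The fallback sets out from 9 and comes back at 10 by a two-stage, anhydrous Friedel–Crafts acylation. Oxalyl chloride with catalytic DMF in CH2Cl2 would convert 9 into (Z)-5-(4-acetoxy-3-methoxyphenyl)-3-(3,4-dimethoxyphenoxy)pent-2-enoyl chloride F7. F7 would then be closed onto ring A with SnCl4 in CH2Cl2 at 0 °C, without water and without a Brønsted superacid, to give 10.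

Step 5. The tert-butyl cation may alkylate the electron-rich ring A, or acid may hydrate the enol ether with ensuing decarboxylation. The fallback sets out from 2 and 3 and comes back at 9, using an ester that is removed without acid. The acyl Meldrum's acid 4, made as in step 2, would be heated with allyl alcohol in toluene to give allyl 5-(4-acetoxy-3-methoxyphenyl)-3-oxopentanoate F8. Triflation as in step 3 would give allyl (Z)-5-(4-acetoxy-3-methoxyphenyl)-3-{[(trifluoromethyl)sulfonyl]oxy}pent-2-enoate F9. Substitution with 7 as in step 4 would give allyl (Z)-5-(4-acetoxy-3-methoxyphenyl)-3-(3,4-dimethoxyphenoxy)pent-2-enoate F10. The allyl ester would then be cleaved under neutral conditions with Pd(PPh3)4 (zerovalent palladium) and PhSiH3 in CH2Cl2 to deliver 9.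

**Further compounds**

F1 | step 4 | 3-[4-(allyloxy)-3-methoxyphenyl]propanoic acid | C=CCOc1ccc(CCC(=O)O)cc1OC
F2 | step 4 | 5-{3-[4-(allyloxy)-3-methoxyphenyl]-1-hydroxypropylidene}-2,2-dimethyl-1,3-dioxane-4,6-dione | C=CCOc1ccc(CCC(O)=C2C(=O)OC(C)(C)OC2=O)cc1OC
F3 | step 4 | tert-butyl 5-[4-(allyloxy)-3-methoxyphenyl]-3-oxopentanoate | C=CCOc1ccc(CCC(=O)CC(=O)OC(C)(C)C)cc1OC
F4 | step 4 | tert-butyl (Z)-5-[4-(allyloxy)-3-methoxyphenyl]-3-{[(trifluoromethyl)sulfonyl]oxy}pent-2-enoate | CC(C)(C)OC(=O)/C=C(\OS(=O)(=O)C(F)(F)F)CCc1ccc(OCC=C)c(OC)c1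
F5 | step 4 | tert-butyl (Z)-5-[4-(allyloxy)-3-methoxyphenyl]-3-(3,4-dimethoxyphenoxy)pent-2-enoate | CC(C)(C)OC(=O)/C=C(\Oc1ccc(OC)c(OC)c1)CCc1ccc(OCC=C)c(OC)c1
F6 | step 4 | tert-butyl (Z)-3-(3,4-dimethoxyphenoxy)-5-(4-hydroxy-3-methoxyphenyl)pent-2-enoate | CC(C)(C)OC(=O)/C=C(\Oc1ccc(OC)c(OC)c1)CCc1ccc(O)c(OC)c1
F7 | step 6 | (Z)-5-(4-acetoxy-3-methoxyphenyl)-3-(3,4-dimethoxyphenoxy)pent-2-enoyl chloride | O=C(Cl)/C=C(\Oc1ccc(OC)c(OC)c1)CCc1ccc(OC(C)=O)c(OC)c1
F8 | step 5 | allyl 5-(4-acetoxy-3-methoxyphenyl)-3-oxopentanoate | C=CCOC(=O)CC(=O)CCc1ccc(OC(C)=O)c(OC)c1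
F9 | step 5 | allyl (Z)-5-(4-acetoxy-3-methoxyphenyl)-3-{[(trifluoromethyl)sulfonyl]oxy}pent-2-enoate | C=CCOC(=O)/C=C(\OS(=O)(=O)C(F)(F)F)CCc1ccc(OC(C)=O)c(OC)c1
F10 | step 5 | allyl (Z)-5-(4-acetoxy-3-methoxyphenyl)-3-(3,4-dimethoxyphenoxy)pent-2-enoate | C=CCOC(=O)/C=C(\Oc1ccc(OC)c(OC)c1)CCc1ccc(OC(C)=O)c(OC)c1
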